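**Plan**

- Retrosynthesis: the O–Si bond (phenol protection) and the C5–propenyl bond (Suzuki) are cut first, and the C3 methyl group is traced back to a C3 methyl ester.
- Enabling feature: in the ring O1–C2–C3–C3a–C7a, C3 carries both the fused arene carbon C3a and a one-carbon branch. Returning C3a from C3 to that branch carbon regenerates the six-membered ring O1–C2–C3–C4(=O)–C4a–C8a of a (2S)-flavanone.
- The flavanone is cut at C2–aryl into 6-bromo-8-methoxychromone and a 4-silyloxy-3,5-dimethoxyphenylboronic acid.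
- Forward: the chromone ring is built, the aryl group is added, and the pyranone ring is contracted to the dihydrofuran ring, extruding C4 as the ester carbon. Ester to methyl, propenylation and desilylation follow.
- Stereochemistry: C2 is set by the chiral Pd catalyst in the conjugate addition. C3 is set by C2 in the ring contraction (trans, also the thermodynamic arrangement next to the ester).

Key step: step 6

Assumption: the Pd/t-BuPyOx addition to the chromone is taken to follow the facial sense known for cyclic enones, so that the (R)-ligand gives the (2S)-flavanone; if the sense is opposite, the (S)-ligand is used with no other change.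

**Route**

Step 1
Reactants: 1 1-(2-hydroxy-3-methoxyphenyl)ethan-1-one
Product: 2 1-(5-bromo-2-hydroxy-3-methoxyphenyl)ethan-1-one
Conditions: NBS, MeCN, 0 °C to rt
Reagents that add atoms: N-bromosuccinimide, O=C1CCC(=O)N1Br
Why: Electrophilic aromatic bromination should go para to the phenol, the only open position activated by OH, since the other free positions are ortho or para to the deactivating acetyl group.

Step 2
Reactants: 2 1-(5-bromo-2-hydroxy-3-methoxyphenyl)ethan-1-one
Product: 4 6-bromo-8-methoxy-4H-chromen-4-one, via enaminone 3 (not isolated)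
Conditions: DMF-DMA, toluene, 100 °C; concentrate; conc. HCl, CH2Cl2, 40 °C
Reagents that add atoms: N,N-dimethylformamide dimethyl acetal, COC(OC)N(C)C
Why: Enaminone condensation of the methyl ketone followed by acid-mediated cyclisation with loss of dimethylamine is the standard chromone annulation of 2'-hydroxyacetophenones.

Step 3
Reactants: 5 4-bromo-2,6-dimethoxyphenol
Product: 6 (4-bromo-2,6-dimethoxyphenoxy)triisopropylsilane
Conditions: TIPSCl, imidazole, DMF, 50 °C
Reagents that add atoms: chlorotriisopropylsilane, CC(C)[Si](Cl)(C(C)C)C(C)C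
Why: Silyl ether protection of the phenol; TIPS is chosen because it should survive organolithium, Pd(II), acidic orthoformate, hydride and Suzuki conditions and leave with fluoride at the end.

Step 4
Reactants: 6 (4-bromo-2,6-dimethoxyphenoxy)triisopropylsilane
Product: 9 [3,5-dimethoxy-4-(triisopropylsilyloxy)phenyl]boronic acid, via aryllithium 7 (not isolated), via lithium aryltriisopropoxyborate 8 (not isolated)
Conditions: n-BuLi, THF, −78 °C; B(OiPr)3, −78 °C to rt; 1 M HCl to pH 5
Reagents that add atoms: triisopropyl borate, CC(C)OB(OC(C)C)OC(C)C; water, O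
Why: Bromine–lithium exchange followed by borylation and hydrolysis; exchange at −78 °C should outpace attack on silicon, and a para-lithiated aryl silyl ether cannot undergo retro-Brook migration.

Step 5
Reactants: 4 6-bromo-8-methoxy-4H-chromen-4-one; 9 [3,5-dimethoxy-4-(triisopropylsilyloxy)phenyl]boronic acid
Product: 10 (2S)-6-bromo-2-[3,5-dimethoxy-4-(triisopropylsilyloxy)phenyl]-8-methoxychroman-4-one
Conditions: Pd(OCOCF3)2 (5 mol %), (R)-t-BuPyOx (6 mol %), NH4PF6 (30 mol %), H2O (5 equiv), ClCH2CH2Cl, 60 °C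
Reagents that add atoms: none
Why: Pd(II)-catalysed asymmetric conjugate addition of an arylboronic acid to a chromone (Hayashi–Miyaura-type 1,4-addition with a pyridine-oxazoline ligand), in which the tert-butyl group of the ligand differentiates the enone faces during aryl-palladium insertion and should set C2 as S, while cationic Pd(II) does not insert into the aryl bromide.

Step 6
Reactants: 10 (2S)-6-bromo-2-[3,5-dimethoxy-4-(triisopropylsilyloxy)phenyl]-8-methoxychroman-4-one
Product: 13 methyl (2S,3S)-5-bromo-2-[3,5-dimethoxy-4-(triisopropylsilyloxy)phenyl]-7-methoxy-2,3-dihydro-1-benzofuran-3-carboxylate, via enol ether 11 (not isolated), via C3-iodane ketal 12 (not isolated)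
Conditions: PhI(OAc)2 (1.2 equiv), conc. H2SO4 (0.5 equiv), HC(OMe)3, rt
Reagents that add atoms: trimethyl orthoformate, COC(OC)OC
Why: Acid and orthoformate convert the C4 ketone into its ketal and the enol ether 11, which PhI(OAc)2 attacks at C3 anti to the C2 aryl group with methanol capture at C4 to give 12; the fused arene carbon C4a, whose C4–C4a bond is antiperiplanar to the pseudo-equatorial C3–I bond, then shifts from C4 to C3 with loss of PhI, and the dimethoxycarbenium ion left at the extruded carbon collapses to the methyl ester. The closest known reaction type is the iodine(III)- or thallium(III)-mediated oxidative ring contraction of flavanones in trimethyl orthoformate (oxidative 1,2-aryl shift of aryl ketone ketals to α-aryl esters). The ring O1–C2–C3–C3a–C7a is closed by a 1,2-shift through a bridged phenonium-type transition state (formally 3-exo-tet attack of the arene ipso carbon on C3, then C4–C4a cleavage), so the six-membered ring loses C4 as the exocyclic ester carbon. The new stereocentre C3 is controlled by C2: iodination anti to the aryl group and migration with inversion at C3 place the ester trans to the aryl group, and because H-3 is α to the ester the trans isomer is also the thermodynamic one; C2 is not touched. The step needs migration of C4a in preference to the 2,3-shift of the C2 aryl group (isoflavone pathway) and to dehydrogenation, which the dialkoxy-stabilised migration origin of the ketal and the diequatorial half-chair of 12 should secure, helped by the 4-silyloxy group being twisted out of conjugation by its two ortho methoxy groups.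

Step 7
Reactants: 13 methyl (2S,3S)-5-bromo-2-[3,5-dimethoxy-4-(triisopropylsilyloxy)phenyl]-7-methoxy-2,3-dihydro-1-benzofuran-3-carboxylate
Product: 14 {(2S,3R)-5-bromo-2-[3,5-dimethoxy-4-(triisopropylsilyloxy)phenyl]-7-methoxy-2,3-dihydro-1-benzofuran-3-yl}methanol
Conditions: LiAlH4, THF, 0 °C; aqueous NaOH work-up
Reagents that add atoms: none
Why: Hydride reduction of the ester to the primary alcohol at 0 °C, where aryl bromide, aryl silyl ether and the benzylic C2–O bond should be inert; C3 is no longer epimerisable afterwards (the descriptor changes to R by priority only).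

Step 8
Reactants: 14 {(2S,3R)-5-bromo-2-[3,5-dimethoxy-4-(triisopropylsilyloxy)phenyl]-7-methoxy-2,3-dihydro-1-benzofuran-3-yl}methanol
Product: 15 {(2S,3R)-5-bromo-2-[3,5-dimethoxy-4-(triisopropylsilyloxy)phenyl]-7-methoxy-2,3-dihydro-1-benzofuran-3-yl}methyl 4-methylbenzenesulfonate
Conditions: TsCl, Et3N, DMAP (cat.), CH2Cl2, 0 °C to rt
Reagents that add atoms: 4-toluenesulfonyl chloride, Cc1ccc(cc1)S(Cl)(=O)=O
Why: Sulfonylation (tosylation) of the only free hydroxyl group, a primary alcohol.

Step 9
Reactants: 15 {(2S,3R)-5-bromo-2-[3,5-dimethoxy-4-(triisopropylsilyloxy)phenyl]-7-methoxy-2,3-dihydro-1-benzofuran-3-yl}methyl 4-methylbenzenesulfonate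
Product: 16 {4-[(2S,3S)-5-bromo-7-methoxy-3-methyl-2,3-dihydro-1-benzofuran-2-yl]-2,6-dimethoxyphenoxy}triisopropylsilane
Conditions: LiEt3BH, THF, 0 °C to rt
Reagents that add atoms: none
Why: SN2 displacement of the primary tosylate by hydride, which at 0 °C should outpace both E2 elimination and reduction of the aryl bromide; neither stereocentre is involved.

Step 10
Reactants: 16 {4-[(2S,3S)-5-bromo-7-methoxy-3-methyl-2,3-dihydro-1-benzofuran-2-yl]-2,6-dimethoxyphenoxy}triisopropylsilane; 17 (E)-prop-1-en-1-ylboronic acid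
Product: 18 {2,6-dimethoxy-4-[(2S,3S)-7-methoxy-3-methyl-5-[(E)-prop-1-en-1-yl]-2,3-dihydro-1-benzofuran-2-yl]phenoxy}triisopropylsilane
Conditions: Pd(dppf)Cl2·CH2Cl2 (5 mol %), K2CO3, 1,4-dioxane/H2O, 80 °C
Reagents that add atoms: none
Why: Suzuki–Miyaura cross-coupling of the aryl bromide with an (E)-alkenylboronic acid should proceed with retention of alkene geometry, and no other halide or pseudohalide is present.

Step 11
Reactants: 18 {2,6-dimethoxy-4-[(2S,3S)-7-methoxy-3-methyl-5-[(E)-prop-1-en-1-yl]-2,3-dihydro-1-benzofuran-2-yl]phenoxy}triisopropylsilane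
Product: 19 odoratisol A
Conditions: TBAF, AcOH, THF, 0 °C to rt
Reagents that add atoms: none
Why: Fluoride-mediated cleavage of the aryl silyl ether, buffered with acetic acid so that no free phenoxide para to the benzylic C2–O bond persists (which could open the ring via a quinone methide and epimerise C2).

**Compound list**

1 | 1-(2-hydroxy-3-methoxyphenyl)ethan-1-one | CC(=O)c1cccc(OC)c1O | starting material
2 | 1-(5-bromo-2-hydroxy-3-methoxyphenyl)ethan-1-one | CC(=O)c1cc(Br)cc(OC)c1O | intermediate
3 | (E)-1-(5-bromo-2-hydroxy-3-methoxyphenyl)-3-(dimethylamino)prop-2-en-1-one | CN(C)/C=C/C(=O)c1cc(Br)cc(OC)c1O | intermediate (not isolated)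
4 | 6-bromo-8-methoxy-4H-chromen-4-one | COc1cc(Br)cc2c1occc2=O | intermediate
5 | 4-bromo-2,6-dimethoxyphenol | COc1cc(Br)cc(OC)c1O | starting material
6 | (4-bromo-2,6-dimethoxyphenoxy)triisopropylsilane | COc1cc(Br)cc(OC)c1O[Si](C(C)C)(C(C)C)C(C)C | intermediate
7 | [3,5-dimethoxy-4-(triisopropylsilyloxy)phenyl]lithium | [Li]c1cc(OC)c(O[Si](C(C)C)(C(C)C)C(C)C)c(OC)c1 | intermediate (not isolated)
8 | lithium [3,5-dimethoxy-4-(triisopropylsilyloxy)phenyl]triisopropoxyborate | [Li+].CC(C)O[B-](OC(C)C)(OC(C)C)c1cc(OC)c(O[Si](C(C)C)(C(C)C)C(C)C)c(OC)c1 | intermediate (not isolated)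
9 | [3,5-dimethoxy-4-(triisopropylsilyloxy)phenyl]boronic acid | OB(O)c1cc(OC)c(O[Si](C(C)C)(C(C)C)C(C)C)c(OC)c1 | intermediate
10 | (2S)-6-bromo-2-[3,5-dimethoxy-4-(triisopropylsilyloxy)phenyl]-8-methoxychroman-4-one | COc1cc(Br)cc2c1O[C@H](c1cc(OC)c(O[Si](C(C)C)(C(C)C)C(C)C)c(OC)c1)CC2=O | intermediate
11 | (2S)-6-bromo-2-[3,5-dimethoxy-4-(triisopropylsilyloxy)phenyl]-4,8-dimethoxy-2H-chromene | COc1cc(Br)cc2c1O[C@H](c1cc(OC)c(O[Si](C(C)C)(C(C)C)C(C)C)c(OC)c1)C=C2OC | intermediate (not isolated)
12 | (2R,3R)-3-[acetoxy(phenyl)-λ3-iodanyl]-6-bromo-2-[3,5-dimethoxy-4-(triisopropylsilyloxy)phenyl]-4,4,8-trimethoxychroman (iodane trans to the aryl group; C2 geometry as in 10) | COc1cc(Br)cc2c1O[C@H](c1cc(OC)c(O[Si](C(C)C)(C(C)C)C(C)C)c(OC)c1)[C@@H]([I](OC(C)=O)c1ccccc1)C2(OC)OC | intermediate (not isolated)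
13 | methyl (2S,3S)-5-bromo-2-[3,5-dimethoxy-4-(triisopropylsilyloxy)phenyl]-7-methoxy-2,3-dihydro-1-benzofuran-3-carboxylate (trans) | Brc1cc(OC)c2c(c1)[C@H](C(=O)OC)[C@@H](c1cc(OC)c(O[Si](C(C)C)(C(C)C)C(C)C)c(OC)c1)O2 | intermediate
14 | {(2S,3R)-5-bromo-2-[3,5-dimethoxy-4-(triisopropylsilyloxy)phenyl]-7-methoxy-2,3-dihydro-1-benzofuran-3-yl}methanol | Brc1cc(OC)c2c(c1)[C@H](CO)[C@@H](c1cc(OC)c(O[Si](C(C)C)(C(C)C)C(C)C)c(OC)c1)O2 | intermediate
15 | {(2S,3R)-5-bromo-2-[3,5-dimethoxy-4-(triisopropylsilyloxy)phenyl]-7-methoxy-2,3-dihydro-1-benzofuran-3-yl}methyl 4-methylbenzenesulfonate | Brc1cc(OC)c2c(c1)[C@H](COS(=O)(=O)c1ccc(C)cc1)[C@@H](c1cc(OC)c(O[Si](C(C)C)(C(C)C)C(C)C)c(OC)c1)O2 | intermediate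
16 | {4-[(2S,3S)-5-bromo-7-methoxy-3-methyl-2,3-dihydro-1-benzofuran-2-yl]-2,6-dimethoxyphenoxy}triisopropylsilane | Brc1cc(OC)c2c(c1)[C@H](C)[C@@H](c1cc(OC)c(O[Si](C(C)C)(C(C)C)C(C)C)c(OC)c1)O2 | intermediate
17 | (E)-prop-1-en-1-ylboronic acid | C/C=C/B(O)O | starting material
18 | {2,6-dimethoxy-4-[(2S,3S)-7-methoxy-3-methyl-5-[(E)-prop-1-en-1-yl]-2,3-dihydro-1-benzofuran-2-yl]phenoxy}triisopropylsilane | C/C=C/c1cc(OC)c2c(c1)[C@H](C)[C@@H](c1cc(OC)c(O[Si](C(C)C)(C(C)C)C(C)C)c(OC)c1)O2 | intermediate
19 | odoratisol A, 2,6-dimethoxy-4-[(2S,3S)-7-methoxy-3-methyl-5-[(E)-prop-1-en-1-yl]-2,3-dihydro-1-benzofuran-2-yl]phenol | C/C=C/c1cc(OC)c2c(c1)[C@H](C)[C@@H](c1cc(OC)c(O)c(OC)c1)O2 | target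

**Step count**

Total steps: 11. Longest linear sequence: 9 steps (steps 1, 2, 5, 6, 7, 8, 9, 10, 11; the branch through steps 3 and 4 is equally long).

**Steps most likely to fail and fallbacks**

Step 6. The contraction may lose out to a 2,3-shift of the electron-rich C2 aryl group, to dehydrogenation, or to attack of the iodine(III) electrophile on the dimethoxyarene. The acid may also strip the silyl ether or ionise the benzylic C2–O bond with loss of enantiopurity. The fallback runs the same contraction without oxidant or acid, as a photochemical Wolff rearrangement. It sets out from 10. LiHMDS, THF, −78 °C, then CF3CO2CH2CF3 would give the 3-trifluoroacetyl flavanone F1. Detrifluoroacetylative diazo transfer (MsN3, Et3N, H2O, MeCN) would give the 3-diazo flavanone F2. Irradiation at 365 nm in MeOH should expel N2 with shift of C4a to C3 and give the ring-contracted ketene F3. Methanol traps F3 as the ester, in part as the cis ester F4. NaOMe in MeOH equilibrates F4 to the trans isomer, and the route is rejoined at 13.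

Step 5. The electron-rich boronic acid may protodeboronate, insertion into the 8-methoxy chromone may be slow, or facial selectivity may be poor. The fallback makes the flavanone racemic by the chalcone route and resolves it. It sets out from 6 and 2. Bromine–lithium exchange of 6 (n-BuLi, THF, −78 °C, via 7) and a DMF quench would give the aldehyde F5. Condensation of F5 with 2 (pyrrolidine, MeOH, 60 °C; Claisen–Schmidt type) would give the 2'-hydroxychalcone F6. F6 should close under the same conditions by oxa-Michael addition to the racemic flavanone F7. Preparative chromatography on a chiral stationary phase separates the enantiomers and returns to the route at 10. The (R)-flavanone F8 is racemised with pyrrolidine via F6 and recycled.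

Step 9. The tosylate may be lost by E2 elimination toward the 3-methylene compound, the neighbouring arene may participate, or hydride may attack the aryl bromide or silicon. The fallback deoxygenates without a sulfonate/hydride pair, by the Mitsunobu–diazene method. It sets out from 14 and bypasses 15. 2-Nitrobenzenesulfonylhydrazide, PPh3, DEAD, THF, −30 °C would give the N-alkyl sulfonylhydrazine F9. On warming to rt, F9 should lose the sulfinic acid to give the monoalkyl diazene F10, which expels N2 and returns to the route at 16.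

**Further compounds**

F1 | step 6 | (2S)-6-bromo-2-[3,5-dimethoxy-4-(triisopropylsilyloxy)phenyl]-8-methoxy-3-(trifluoroacetyl)chroman-4-one (C3 epimers or enol; C2 as in 10) | COc1cc(Br)cc2c1O[C@H](c1cc(OC)c(O[Si](C(C)C)(C(C)C)C(C)C)c(OC)c1)C(C(=O)C(F)(F)F)C2=O
F2 | step 6 | 6-bromo-3-diazo-2-[3,5-dimethoxy-4-(triisopropylsilyloxy)phenyl]-8-methoxychroman-4-one (C2 as in 10) | COc1cc(Br)cc2c1O[C@H](c1cc(OC)c(O[Si](C(C)C)(C(C)C)C(C)C)c(OC)c1)C(=[N+]=[N-])C2=O
F3 | step 6 | {5-bromo-2-[3,5-dimethoxy-4-(triisopropylsilyloxy)phenyl]-7-methoxy-1-benzofuran-3(2H)-ylidene}methanone (ketene; C2 as in 10) | COc1cc(Br)cc2c1O[C@H](c1cc(OC)c(O[Si](C(C)C)(C(C)C)C(C)C)c(OC)c1)C2=C=O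
F4 | step 6 | methyl (2S,3R)-5-bromo-2-[3,5-dimethoxy-4-(triisopropylsilyloxy)phenyl]-7-methoxy-2,3-dihydro-1-benzofuran-3-carboxylate (cis) | Brc1cc(OC)c2c(c1)[C@@H](C(=O)OC)[C@@H](c1cc(OC)c(O[Si](C(C)C)(C(C)C)C(C)C)c(OC)c1)O2
F5 | step 5 | 3,5-dimethoxy-4-(triisopropylsilyloxy)benzaldehyde | O=Cc1cc(OC)c(O[Si](C(C)C)(C(C)C)C(C)C)c(OC)c1
F6 | step 5 | (E)-1-(5-bromo-2-hydroxy-3-methoxyphenyl)-3-[3,5-dimethoxy-4-(triisopropylsilyloxy)phenyl]prop-2-en-1-one | COc1cc(Br)cc(c1O)C(=O)/C=C/c1cc(OC)c(O[Si](C(C)C)(C(C)C)C(C)C)c(OC)c1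
F7 | step 5 | rac-6-bromo-2-[3,5-dimethoxy-4-(triisopropylsilyloxy)phenyl]-8-methoxychroman-4-one | COc1cc(Br)cc2c1OC(c1cc(OC)c(O[Si](C(C)C)(C(C)C)C(C)C)c(OC)c1)CC2=O
F8 | step 5 | (2R)-6-bromo-2-[3,5-dimethoxy-4-(triisopropylsilyloxy)phenyl]-8-methoxychroman-4-one | COc1cc(Br)cc2c1O[C@@H](c1cc(OC)c(O[Si](C(C)C)(C(C)C)C(C)C)c(OC)c1)CC2=O
F9 | step 9 | N-({(2S,3R)-5-bromo-2-[3,5-dimethoxy-4-(triisopropylsilyloxy)phenyl]-7-methoxy-2,3-dihydro-1-benzofuran-3-yl}methyl)-2-nitrobenzenesulfonohydrazide (alkylated on the sulfonylated nitrogen) | Brc1cc(OC)c2c(c1)[C@H](CN(N)S(=O)(=O)c1ccccc1[N+](=O)[O-])[C@@H](c1cc(OC)c(O[Si](C(C)C)(C(C)C)C(C)C)c(OC)c1)O2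
F10 | step 9 | ({(2S,3R)-5-bromo-2-[3,5-dimethoxy-4-(triisopropylsilyloxy)phenyl]-7-methoxy-2,3-dihydro-1-benzofuran-3-yl}methyl)diazene | Brc1cc(OC)c2c(c1)[C@H](CN=N)[C@@H](c1cc(OC)c(O[Si](C(C)C)(C(C)C)C(C)C)c(OC)c1)O2
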